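I began with the catalyst's death.

left-handed substrate 10 mM; coupling partner 3.00 equiv; protic impurity 0.200 mM; free catalyst 5 mol%; right-handed substrate 10 mM; time 15 d

    free catalyst + left-handed substrate ⇌ catalyst intermediate A (K1 = 96 /M, k1 = 1670 /M/h)
    coupling partner + catalyst intermediate A → free catalyst + left-handed product (k2 = 46.3 /M/h)
    free catalyst + right-handed substrate ⇌ catalyst intermediate B (K3 = 75.5 /M, k3 = 7090 /M/h)
    coupling partner + protic impurity → quenched reagent (k4 = 143 /M/h)
    coupling partner + catalyst intermediate B → free catalyst + right-handed product (k5 = 19.8 /M/h)
    coupling partner + free catalyst → spent catalyst B (k6 = 7.16 /M/h)
    free catalyst → spent catalyst A (k7 = 0.0348 /h)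

1. share of the left-handed substrate and right-handed substrate together used up at 15 d
2. left-handed product at 15 d, in percent of the left-handed substrate and right-handed substrate together charged
3. right-handed substrate at 15 d, in percent of the left-handed substrate and right-handed substrate together charged
4. right-handed product at 15 d, in percent of the left-handed substrate and right-handed substrate together charged

I reckoned the charges on the left-handed substrate, as stated: coupling partner B = 30.0 mM, catalyst 0.500 mM. Two rates mattered. Free catalyst dies at D = 0.250 /h, the partner route plus the lone decay, and the partner route is faster. Intermediate A loses its substrate at 17.4 /h, faster than it couples at 1.39 /h, so I held it in equilibrium with free catalyst. The logarithm of the left-handed substrate then falls in proportion to free catalyst, at L = 0.0667 /h if the catalyst charge stood free.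

Free catalyst's curve needs no tracing. The dying steps act on free catalyst, so the area under that curve is the charge over D, however much sits bound, provided the catalyst dies within the run; its life, stretched by binding at the charged substrates, is 10.9 h, short against 15 d. Replacing the curve by that mean gives Λ = L/D = 0.267, the logarithm of how far the left-handed substrate falls before the catalyst is dead. I held B at its charge, as an assumption; B stands in both L and D. Intermediate B loses its substrate at 93.9 /h, faster than it couples at 0.594 /h, so I held it in equilibrium too, and the right-handed substrate receives Λ/s, where s = 2.97 is the selectivity factor. So I committed to conversion 16.0%, left-handed product 11.7%, right-handed substrate 45.7% and right-handed product 4.30%.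

The forecast gave 28.3%, 19.6%, 41.3% and 8.7%, in that order, on other charges than mine: “I took 3 equiv and 5 mol% against the 20 mM total substrate”.

The flask gave 15.0%, 10.8%, 45.8% and 4.20%, and ten times the time changed nothing. The neighbour flask with 20 mol% of catalyst has Λ = 1.07, so I reckoned 34.3% of its left-handed substrate left, and it kept 39%. For its right-handed substrate I reckoned 69.7%, and it kept 72%. Its conversion came out at 48.0% by reckoning and 44.5% in the neighbour flask.

The rate constants are invented, and the outcome is calculated.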